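**Retrosynthetic overview**
1. The target's vicinal tertiary Br / secondary Cl comes from anti-chlorohydrin formation on the ring-B trisubstituted alkene, then OH→Br with retention. The C2 bromide comes from the C2 alcohol by SN2 inversion.
2. The exocyclic methylene comes from Wittig methylenation of a spiro ketone.
3. The spiro[5.5]undecane core and ring B come from a Diels–Alder reaction of isoprene with 2-methylene-3,3-dimethyl-4-silyloxycyclohexanone. This forms ring B second.
4. Ring A comes first, built from (R)-pantolactone. Pantolactone supplies the carbinol stereocentre next to the gem-dimethyl carbon, and that centre controls all the later stereocentres.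

Assumptions (one line): D-(R)-pantolactone is the starting material, and the Diels–Alder gives the para adduct with the new C–C bond anti to the OTBS group (diastereomers separable).

---

**Step 1**
Reactants: 1 (R)-pantolactone
Product: 2 TBS ether
Conditions: TBSCl, imidazole, DMF, rt
Reagents that add atoms: TBSCl, CC(C)(C)[Si](C)(C)Cl
Why: Silylation protects the secondary alcohol without touching the stereocentre.

**Step 2**
Reactants: 2
Product: 3 lactol
Conditions: DIBAL-H, CH2Cl2, −78 °C
Reagents that add atoms: none
Why: DIBAL stops at the hemiacetal stage for a hindered lactone, giving a masked aldehyde.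

**Step 3**
Reactants: 3
Product: 4 (3S)-3-OTBS-2,2-dimethylpent-4-en-1-ol
Conditions: Ph3PCH3Br, KOtBu, THF, 0 °C→rt
Reagents that add atoms: methylenetriphenylphosphorane, C=P(c1ccccc1)(c1ccccc1)c1ccccc1
Why: Wittig methylenation of the open-chain aldehyde form of the lactol installs the vinyl group; the CH–OTBS stereocentre is untouched.

**Step 4**
Reactants: 4
Product: 5 aldehyde
Conditions: Dess–Martin periodinane, NaHCO3, CH2Cl2, rt
Reagents that add atoms: none
Why: Mild oxidation of the neopentyl primary alcohol; the carbon next to the carbonyl is quaternary, so nothing epimerises.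

**Step 5**
Reactants: 5
Product: 6 enol ether
Conditions: Ph3P+CH2OMe Cl−, KOtBu, THF, 0 °C
Reagents that add atoms: (methoxymethylene)triphenylphosphorane, COC=P(c1ccccc1)(c1ccccc1)c1ccccc1
Why: Wittig one-carbon homologation; this CH2 becomes ring carbon C2 of the dienophile (the spiro carbon of the target).

**Step 6**
Reactants: 6
Product: 7 (4S)-4-OTBS-3,3-dimethylhex-5-enal
Conditions: 2 M HCl, THF, rt
Reagents that add atoms: water, O
Why: Enol-ether hydrolysis gives the homologated aldehyde.

**Step 7**
Reactants: 7
Product: 8 diene alcohol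
Conditions: CH2=CHMgBr, THF, −78→0 °C
Reagents that add atoms: vinylmagnesium bromide, C=C[Mg]Br
Why: Grignard addition supplies the second alkene for ring closure. The new carbinol is destroyed in step 9, so its configuration is irrelevant.

**Step 8**
Reactants: 8
Product: 9 cyclohexenol
Conditions: Grubbs II (5 mol%), CH2Cl2 (0.01 M), 40 °C
Reagents that add atoms: none
Why: Ring-closing metathesis of the 1,7-diene gives the cis-cyclohexene; the gem-dimethyl group helps cyclisation (Thorpe–Ingold effect).

**Step 9**
Reactants: 9
Product: 10 (4S)-4-OTBS-5,5-dimethylcyclohex-2-enone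
Conditions: Dess–Martin periodinane, NaHCO3, CH2Cl2, rt
Reagents that add atoms: none
Why: Oxidising the allylic alcohol leaves the enone with a single enolisable α′-CH2, which sets up regiospecific methylenation.

**Step 10**
Reactants: 10
Product: 11 Mannich base
Conditions: LDA, THF, −78 °C; then Me2N+=CH2 I−, −78 °C→rt
Reagents that add atoms: Eschenmoser's salt, C[N+](C)=C.[I-]
Why: The kinetic α′-enolate undergoes a Mannich reaction; the new α-stereocentre is epimerisable and is erased in step 12.

**Step 11**
Reactants: 11
Product: 12 saturated Mannich base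
Conditions: H2 (1 atm), 10% Pd/C, EtOAc, rt
Reagents that add atoms: none
Why: Hydrogenation of the disubstituted enone C=C gives the saturated ketone needed for ring A. This is done at the Mannich-base stage because the exocyclic methylene would not survive it.

**Step 12**
Reactants: 12
Product: 13 (4S)-4-OTBS-3,3-dimethyl-2-methylenecyclohexanone (dienophile)
Conditions: MeI, CH2Cl2; then DBU, rt
Reagents that add atoms: none (the NMe3 leaves)
Why: Quaternisation and E1cB elimination (Hofmann-type) give the α-methylene ketone.

**Step 13**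
Reactants: 13 and 14 isoprene
Product: 15 spiro ketone
Conditions: Me2AlCl, CH2Cl2, −78→0 °C
Reagents that add atoms: isoprene (14), C=CC(C)=C
Why: A Lewis-acid-promoted Diels–Alder reaction gives the para regioisomer, which places the Me-bearing alkene carbon at C9. The new quaternary spiro centre forms by attack anti to the pseudo-axial OTBS on the adjacent ring, controlled by the C2 stereocentre.

**Step 14**
Reactants: 15
Product: 16 exocyclic alkene
Conditions: Ph3PCH3Br, KOtBu, toluene, 90 °C
Reagents that add atoms: methylenetriphenylphosphorane, C=P(c1ccccc1)(c1ccccc1)c1ccccc1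
Why: Wittig methylenation of the hindered ketone installs the exocyclic methylene; no stereocentre is touched.

**Step 15**
Reactants: 16
Product: 17 alcohol
Conditions: TBAF, THF, 50 °C
Reagents that add atoms: none
Why: Fluoride removes the silyl group with retention at C2.

**Step 16**
Reactants: 17
Product: 18 (2R)-bromide
Conditions: PPh3, CBr4, CH2Cl2, 0→40 °C
Reagents that add atoms: carbon tetrabromide, BrC(Br)(Br)Br
Why: Appel SN2 inversion converts the (S)-alcohol into the (R)-bromide; the alcohol is axial in the preferred chair, so backside attack is feasible.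

**Step 17**
Reactants: 18
Product: 19 trans-chlorohydrin
Conditions: NCS, acetone/H2O (4:1), 0 °C
Reagents that add atoms: N-chlorosuccinimide, O=C1CCC(=O)N1Cl; water, O
Why: Halohydrin formation through a chloronium ion puts water on the tertiary C9 and Cl on the secondary C10, trans. The chloronium forms on the face anti to the pseudo-axial exocyclic alkene carbon of the spiro centre, so Cl ends up on the same side as the CMe2 carbon, as in the target.

**Step 18**
Reactants: 19
Product: 20 obtusane
Conditions: TMSBr, CH2Cl2, −78→−20 °C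
Reagents that add atoms: bromotrimethylsilane, C[Si](C)(C)Br
Why: SN1-type substitution of the tertiary alcohol is assisted by the anti-periplanar chlorine (chloronium), so bromide attacks anti to it and the net result is retention.

---

**Compound list**

| # | Name | SMILES | Role |
|---|---|---|---|
| 1 | (R)-pantolactone, (3R)-3-hydroxy-4,4-dimethyloxolan-2-one | O=C1OCC(C)(C)[C@H]1O | starting material |
| 2 | (3R)-3-OTBS-4,4-dimethyloxolan-2-one | O=C1OCC(C)(C)[C@H]1O[Si](C)(C)C(C)(C)C | intermediate |
| 3 | (3R)-3-OTBS-4,4-dimethyloxolan-2-ol (lactol, anomer mixture) | OC1OCC(C)(C)[C@H]1O[Si](C)(C)C(C)(C)C | intermediate |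
| 4 | (3S)-3-OTBS-2,2-dimethylpent-4-en-1-ol | OCC(C)(C)[C@@H](O[Si](C)(C)C(C)(C)C)C=C | intermediate |
| 5 | (3S)-3-OTBS-2,2-dimethylpent-4-enal | O=CC(C)(C)[C@@H](O[Si](C)(C)C(C)(C)C)C=C | intermediate |
| 6 | (4S)-4-OTBS-1-methoxy-3,3-dimethylhexa-1,5-diene (E/Z mixture) | COC=CC(C)(C)[C@@H](O[Si](C)(C)C(C)(C)C)C=C | intermediate |
| 7 | (4S)-4-OTBS-3,3-dimethylhex-5-enal | O=CCC(C)(C)[C@@H](O[Si](C)(C)C(C)(C)C)C=C | intermediate |
| 8 | (6S)-6-OTBS-5,5-dimethylocta-1,7-dien-3-ol (C3 epimers) | C=CC(O)CC(C)(C)[C@@H](O[Si](C)(C)C(C)(C)C)C=C | intermediate |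
| 9 | (4S)-4-OTBS-5,5-dimethylcyclohex-2-en-1-ol (C1 epimers) | OC1C=C[C@H](O[Si](C)(C)C(C)(C)C)C(C)(C)C1 | intermediate |
| 10 | (4S)-4-OTBS-5,5-dimethylcyclohex-2-en-1-one | O=C1C=C[C@H](O[Si](C)(C)C(C)(C)C)C(C)(C)C1 | intermediate |
| 11 | (4S)-4-OTBS-6-[(dimethylamino)methyl]-5,5-dimethylcyclohex-2-en-1-one (C6 epimers) | O=C1C=C[C@H](O[Si](C)(C)C(C)(C)C)C(C)(C)C1CN(C)C | intermediate |
| 12 | (4S)-4-OTBS-2-[(dimethylamino)methyl]-3,3-dimethylcyclohexan-1-one (C2 epimers) | O=C1CC[C@H](O[Si](C)(C)C(C)(C)C)C(C)(C)C1CN(C)C | intermediate |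
| 13 | (4S)-4-OTBS-3,3-dimethyl-2-methylidenecyclohexan-1-one | O=C1CC[C@H](O[Si](C)(C)C(C)(C)C)C(C)(C)C1=C | intermediate |
| 14 | isoprene | C=CC(C)=C | starting material |
| 15 | (2S,6R)-2-OTBS-1,1,9-trimethylspiro[5.5]undec-9-en-5-one | O=C1CC[C@H](O[Si](C)(C)C(C)(C)C)C(C)(C)[C@]12CCC(C)=CC2 | intermediate |
| 16 | (2S,6S)-2-OTBS-1,1,9-trimethyl-5-methylidenespiro[5.5]undec-9-ene | C=C1CC[C@H](O[Si](C)(C)C(C)(C)C)C(C)(C)[C@]12CCC(C)=CC2 | intermediate |
| 17 | (2S,6S)-1,1,9-trimethyl-5-methylidenespiro[5.5]undec-9-en-2-ol | C=C1CC[C@H](O)C(C)(C)[C@]12CCC(C)=CC2 | intermediate |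
| 18 | (2R,6S)-2-bromo-1,1,9-trimethyl-5-methylidenespiro[5.5]undec-9-ene | C=C1CC[C@@H](Br)C(C)(C)[C@]12CCC(C)=CC2 | intermediate |
| 19 | (2R,6S,9S,10S)-2-bromo-10-chloro-1,1,9-trimethyl-5-methylidenespiro[5.5]undecan-9-ol | C=C1CC[C@@H](Br)C(C)(C)[C@]12CC[C@](C)(O)[C@@H](Cl)C2 | intermediate |
| 20 | obtusane, (2R,6S,9S,10S)-2,9-dibromo-10-chloro-1,1,9-trimethyl-5-methylidenespiro[5.5]undecane | C=C1CC[C@@H](Br)C(C)(C)[C@]12CC[C@](C)(Br)[C@@H](Cl)C2 | target |

---

**Total step count:** 18.
**Longest linear sequence:** 18 steps from (R)-pantolactone (isoprene joins at step 13).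

**Three steps most likely to fail**
1. **Step 13, Diels–Alder.** The dienophile is hindered by the adjacent quaternary carbon, and the regiochemistry and face selectivity are uncertain.
   - Fallback: form the C1–C6 bond instead by an Ireland–Claisen [3,3] rearrangement of a prenyl-type ester of 4-methylcyclohex-3-ene-1-carboxylic acid, then close ring A by RCM.
2. **Step 16, Appel inversion.** SN2 at a secondary carbon flanked by a quaternary carbon is sluggish and may give elimination or methyl-shift products.
   - Fallback: avoid the SN2 trajectory with a radical halogen-atom-transfer bromination of the derived xanthate using BrCCl3, which favours the equatorial bromide.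
3. **Steps 17–18, chlorohydrin then bromide.** The face selectivity, chemoselectivity over the exocyclic alkene, and clean retention through the chloronium are all uncertain.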